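The C11–O bond of the secondary acetate is the disconnection on which the route rests. An acetoxy group on C11, the side-chain carbon attached to C9 of the trans-decalin (rings A/B), is what Baeyer–Villiger oxidation of a C11 methyl ketone leaves. In one operation the key step inserts oxygen between C11 and the acetyl carbonyl with retention, turning a carbon stereocentre set by enolate alkylation into the 11S carbinol ester. Its precursor is the 8α-hydroxy C11-acetyl labdane already carrying the complete E-enoate chain. It is built from (+)-sclareolide, whose sixteen carbons become C1–C11, C17–C20 and the acetate carbonyl. The C8=C17 alkene stays masked as the tertiary alcohol until the end.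

Key step: step 4

Remark: labdane numbering is used throughout (C8 carbinol/alkene carbon, C9 ring CH, C11 the carbon on C9, C17 the C8 methyl or methylene; the lactone carbonyl carbon is called C12′), and bromide 2 is assumed to be the pure E isomer.

Step 1
Reactants: 1 (+)-sclareolide; 2 methyl (E)-4-bromo-3-methylbut-2-enoate
Product: 4 (11S)-11-[(E)-4-methoxy-2-methyl-4-oxobut-2-enyl]sclareolide, via sclareolide lithium enolate 3 (not isolated)
Conditions: LDA (1.1 equiv), THF, −78 °C; then 2 (1.3 equiv), DMPU, −78 → −40 °C
Reagents that add atoms: methyl (E)-4-bromo-3-methylbut-2-enoate (2), BrC/C(C)=C/C(=O)OC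
Why: Kinetic lithium enolate alkylation (SN2 at the primary allylic bromide, whose methyl-bearing β-carbon discourages conjugate addition) on the rigid trans-fused γ-lactone, in which the β face of C11 is screened by the axial C17 and C20 methyls, so the electrophile should enter from the α face, cis to H-9, and fix C11 as S, while the E geometry of the enoate is carried over unchanged from 2.

Step 2
Reactants: 4 (11S)-11-[(E)-4-methoxy-2-methyl-4-oxobut-2-enyl]sclareolide; 5 N,O-dimethylhydroxylamine hydrochloride
Product: 6 methyl (11S,13E)-8α-hydroxy-11-[methoxy(methyl)carbamoyl]labd-13-en-15-oate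
Conditions: 5 (3 equiv), AlMe3 (3 equiv), CH2Cl2, 0 °C → rt; aq. Rochelle salt; crude product taken on
Reagents that add atoms: N,O-dimethylhydroxylamine hydrochloride (5), CNOC.Cl
Why: Weinreb aminolysis with the aluminium amide made from AlMe3 and 5 opens the lactone at the acyl C–O bond (C8–O is untouched and C11 is not enolised, so both centres keep their configuration), the s-cis lactone being far more electrophilic towards the Lewis-acidic amide than the conjugated β,β-disubstituted methyl ester, which should need prolonged heating to react.

Step 3
Reactants: 6 methyl (11S,13E)-8α-hydroxy-11-[methoxy(methyl)carbamoyl]labd-13-en-15-oate; 7 methylmagnesium bromide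
Product: 9 methyl (11S,13E)-11-acetyl-8α-hydroxylabd-13-en-15-oate, via N,O-chelated bromomagnesium adduct 8 (not isolated)
Conditions: 7 (3.5 equiv), THF, −20 → 0 °C; pH 7 phosphate buffer, 0 °C
Reagents that add atoms: methylmagnesium bromide (7), C[Mg]Br
Why: Weinreb ketone synthesis, in which the first equivalent deprotonates the C8 hydroxyl and methyl addition then gives the N,O-chelated adduct 8 that cannot collapse and over-add before the neutral quench, the chelation-activated amide being expected to react at −20 to 0 °C well before the deactivated β,β-disubstituted enoate, while the cold buffered work-up leaves the enolisable C11 centre untouched.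

Step 4
Reactants: 9 methyl (11S,13E)-11-acetyl-8α-hydroxylabd-13-en-15-oate
Product: 11 methyl (11S,13E)-11-acetoxy-8α-hydroxylabd-13-en-15-oate, via Criegee adduct 10 (not isolated)
Conditions: mCPBA (3 equiv), NaHCO3, CH2Cl2, 0 °C → rt, dark
Reagents that add atoms: mCPBA, O=C(OO)c1cccc(Cl)c1
Why: The peracid adds to the ketone carbonyl of 9 (the open form, in equilibrium with its hemiketal) to give Criegee adduct 10, and C11 then shifts from the acyl carbon to the proximal peroxide oxygen, anti-periplanar to the breaking O–O bond, as 3-chlorobenzoate leaves, which forms the C11–O and O–C(acyl) bonds of the acetate. The closest known reaction type is the Baeyer–Villiger oxidation of sec-alkyl methyl ketones, including the 8α-hydroxy methyl ketone derived from sclareolide itself, which gives an 11-acetoxy-8-ol. No ring is closed, so there is no mode of closure to specify. The new C11–O stereocentre arises by a concerted 1,2-shift with retention, so its 11S configuration is controlled by the α-face alkylation of step 1 and not by the oxidant. The step needs migration of the secondary C11 in preference to methyl, which the better ability of the more substituted carbon to carry positive charge in the transition state secures, and it needs chemoselectivity over epoxidation, which is secured because the only alkene present is the electron-poor β,β-disubstituted enoate while C8=C17 is still masked as the alcohol. The bicarbonate buffer should keep the tertiary C8 alcohol from acid-induced dehydration or addition to the enoate.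

Step 5
Reactants: 11 methyl (11S,13E)-11-acetoxy-8α-hydroxylabd-13-en-15-oate
Product: 13 methyl (11S,13E)-11-acetoxylabda-8(17),13-dien-15-oate, via 8-O-chlorosulfite 12 (not isolated)
Conditions: SOCl2 (2 equiv), pyridine, CH2Cl2, −78 °C
Reagents that add atoms: none
Why: Low-temperature chlorosulfite dehydration of E2 type, in which the equatorial 8α C–O bond is anti-periplanar only to a C–H bond of the freely rotating axial C17 methyl (H-7 and H-9 are gauche to it), so pyridine should remove a C17 proton and give the exocyclic 8(17)-alkene, the acetate, the enoate and all four stereocentres being spectators and the minor Δ7 and Δ8 isomers being removable on AgNO3-impregnated silica.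

Compound list
1 | (+)-sclareolide (trans-fused γ-lactone on the trans-decalin; 8α-O, 9β-CH2, 17β- and 20β-methyls) | C[C@@]12CC[C@H]3C(C)(C)CCC[C@]3(C)[C@H]1CC(=O)O2 | starting material
2 | methyl (E)-4-bromo-3-methylbut-2-enoate | BrC/C(C)=C/C(=O)OC | starting material
3 | sclareolide lithium enolate (C11=C12′ enolate) | C[C@@]12CC[C@H]3C(C)(C)CCC[C@]3(C)[C@H]1C=C([O-])O2.[Li+] | intermediate
4 | (11S)-11-[(E)-4-methoxy-2-methyl-4-oxobut-2-enyl]sclareolide (new CH2 on the α face of the lactone, cis to H-9) | C[C@@]12CC[C@H]3C(C)(C)CCC[C@]3(C)[C@H]1[C@H](C/C(C)=C/C(=O)OC)C(=O)O2 | intermediate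
5 | N,O-dimethylhydroxylamine hydrochloride | CNOC.Cl | starting material
6 | methyl (11S,13E)-8α-hydroxy-11-[methoxy(methyl)carbamoyl]labd-13-en-15-oate | C[C@@]1(O)CC[C@H]2C(C)(C)CCC[C@]2(C)[C@H]1[C@H](C/C(C)=C/C(=O)OC)C(=O)N(C)OC | intermediate
7 | methylmagnesium bromide | C[Mg]Br | starting material
8 | N,O-chelated bromomagnesium adduct of 6 (tetrahedral hemiaminal alkoxide; C8 alkoxide also magnesiated) | C[C@@]1(O[Mg]Br)CC[C@H]2C(C)(C)CCC[C@]2(C)[C@H]1[C@H](C/C(C)=C/C(=O)OC)C(C)(O[Mg]Br)N(C)OC | intermediate
9 | methyl (11S,13E)-11-acetyl-8α-hydroxylabd-13-en-15-oate (open form; equilibrates with its cyclic hemiketal) | C[C@@]1(O)CC[C@H]2C(C)(C)CCC[C@]2(C)[C@H]1[C@H](C/C(C)=C/C(=O)OC)C(C)=O | intermediate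
10 | Criegee adduct of 9 with mCPBA (peroxy hemiketal) | C[C@@]1(O)CC[C@H]2C(C)(C)CCC[C@]2(C)[C@H]1[C@H](C/C(C)=C/C(=O)OC)C(C)(O)OOC(=O)c1cccc(Cl)c1 | intermediate
11 | methyl (11S,13E)-11-acetoxy-8α-hydroxylabd-13-en-15-oate | C[C@@]1(O)CC[C@H]2C(C)(C)CCC[C@]2(C)[C@H]1[C@H](C/C(C)=C/C(=O)OC)OC(C)=O | intermediate
12 | 8-O-chlorosulfite of 11 | C[C@@]1(OS(=O)Cl)CC[C@H]2C(C)(C)CCC[C@]2(C)[C@H]1[C@H](C/C(C)=C/C(=O)OC)OC(C)=O | intermediate
13 | methyl (5S,9S,10S,11S,13E)-11-acetoxylabda-8(17),13-dien-15-oate (CNP0309821.1) | C=C1CC[C@H]2C(C)(C)CCC[C@]2(C)[C@H]1[C@H](C/C(C)=C/C(=O)OC)OC(C)=O | target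

Total step count: 5. Longest linear sequence: 5 steps (1 → 4 → 6 → 9 → 11 → 13).

Steps most likely to fail

Step 3. The Grignard reagent may attack the conjugated ester competitively, or the C8 alkoxide may return onto the amide carbonyl before methyl transfer. The fallback takes the ester out of play as its carboxylate, sets out from 4 and comes back at 9, and so also bypasses the aminolysis of step 2. Saponification of the enoate (LiOH, THF/H2O, then acidification to pH 3, which re-closes any opened lactone) would give (E)-3-methyl-4-[(11S)-sclareolid-11-yl]but-2-enoic acid F1. Methyllithium (3.5 equiv, THF, −78 °C) should then add once to the lactone carbonyl, the lithium carboxylate being inert and the lithium lactolate stable at this temperature, to give (11S,13E)-11-acetyl-8α-hydroxylabd-13-en-15-oic acid F2. Esterification with trimethylsilyldiazomethane (MeOH/toluene, 0 °C) would return 9.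

Step 1. The basic lactone enolate may take a γ-proton from the bromoenoate, or add in conjugate fashion with subsequent ring closure, instead of displacing bromide. The fallback builds the side chain in stages from an electrophile with no acidic or acceptor site, sets out from 1 and comes back at 4. Enolate 3 and 3-bromo-2-methylpropene (THF, −78 °C) should give, under the same α-face control, (11S)-11-(2-methylallyl)sclareolide F3. Ozonolysis (O3, CH2Cl2/MeOH, −78 °C; Me2S) would give (11S)-11-(2-oxopropyl)sclareolide F4. Horner–Wadsworth–Emmons olefination with trimethyl phosphonoacetate and NaH (THF, 0 °C → rt) should give 4 after chromatographic removal of the minor Z isomer.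

Step 5. The tertiary chlorosulfite may ionise, so that regiocontrol in the proton removal is lost and the endocyclic alkenes grow. The fallback replaces the base-induced anti elimination by a thermal intramolecular syn elimination, sets out from 11 and comes back at 13. Burgess reagent (benzene, rt → 50 °C) would convert the alcohol into methyl (11S,13E)-11-acetoxy-8α-{[N-(methoxycarbonyl)sulfamoyl]oxy}labd-13-en-15-oate F5. Its fragmentation through a six-membered transition state should favour the three eclipsable hydrogens of C17 over the single gauche H-7α and H-9α.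

Further compounds
F1 | step 3 | (E)-3-methyl-4-[(11S)-sclareolid-11-yl]but-2-enoic acid | C[C@@]12CC[C@H]3C(C)(C)CCC[C@]3(C)[C@H]1[C@H](C/C(C)=C/C(=O)O)C(=O)O2
F2 | step 3 | (11S,13E)-11-acetyl-8α-hydroxylabd-13-en-15-oic acid | C[C@@]1(O)CC[C@H]2C(C)(C)CCC[C@]2(C)[C@H]1[C@H](C/C(C)=C/C(=O)O)C(C)=O
F3 | step 1 | (11S)-11-(2-methylallyl)sclareolide | C[C@@]12CC[C@H]3C(C)(C)CCC[C@]3(C)[C@H]1[C@H](CC(C)=C)C(=O)O2
F4 | step 1 | (11S)-11-(2-oxopropyl)sclareolide | C[C@@]12CC[C@H]3C(C)(C)CCC[C@]3(C)[C@H]1[C@H](CC(C)=O)C(=O)O2
F5 | step 5 | methyl (11S,13E)-11-acetoxy-8α-{[N-(methoxycarbonyl)sulfamoyl]oxy}labd-13-en-15-oate | C[C@@]1(OS(=O)(=O)NC(=O)OC)CC[C@H]2C(C)(C)CCC[C@]2(C)[C@H]1[C@H](C/C(C)=C/C(=O)OC)OC(C)=O
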